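50.9% of the intermediate D leaving forward became target in my reckoning: this branch share is the capture rate by reagent at its saturation concentration, a pseudo-first-order rate, divided by that rate plus the loss rate to side product, and it is the selectivity I carried through this flask.

    substrate ⇌ intermediate A (K1 = 2.9, k1 = 7.9 × 10⁻⁴ min⁻¹)
    substrate + reagent ⇌ intermediate B (K2 = 610 M⁻¹, k2 = 0.36 M⁻¹ min⁻¹)
    substrate ⇌ intermediate C (K3 = 45, k3 = 0.0043 min⁻¹)
    intermediate C ⇌ intermediate D (K4 = 0.93, k4 = 5.7 × 10⁻⁴ min⁻¹)
    intermediate D → side product (k5 = 5.2 × 10⁻⁴ min⁻¹)
    reagent + intermediate D → target (k6 = 0.27 M⁻¹ min⁻¹)
    gas ⇌ reagent, rate k7*(csat - [reagent]) (k7 = 0.012 min⁻¹, csat = 2.0 mM)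

substrate 28 mM; gas 2.0 mM (held); time 10 d

1. the target standing at 10 d, as a percentage of the substrate charged
2. the change that raises the amount of target at 10 d, in percent of the substrate charged most ("none" if none brings more than 2 percentage points) (theta / delta / none)
3. amount of target at 10 d, in percent of the substrate charged, after theta

- theta: doubling the transfer coefficient of step 7, all else as stated
- delta: doubling the saturation concentration of gas, all else as stated

I reckoned with rates and shares of the charge. With capture at 5.40 × 10⁻⁴ min⁻¹ and loss at 5.2 × 10⁻⁴ min⁻¹, intermediate D leaves at 1.53 d⁻¹, and I took that as the rate of the drain before any slowing. The first slowing is the return to intermediate C. Taking intermediate D as steady against it, I got 0.341 of intermediate D per intermediate C, so intermediate D is a fraction 0.254 of that pair. The second slowing is that, with the undrained forms taken at their equilibrium ratios, the pair makes up a fraction 0.922 of the undrained charge. Together they bring the drain down to 0.358 d⁻¹, which gave me an estimate of 2.80% undrained at 10 d.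

The third slowing acts on capture. Supplying the target's reagent over 10 d needs a mean shortfall of 4.13% below saturation, so the branch share falls to 49.9%, and I committed to 48.5%. Theta halves that shortfall, giving a share of 50.4% and 49.0% of target. Delta lifts the plain share to 67.5%, a step of 17 percentage points against 0.50 points for theta, so I chose delta.

The forecast gave 46.5% (range 43% to 50%), lower than my figure, then 48.5% after theta (range 45% to 52%), and delta as best, on the ground that “doubling csat roughly doubles reagent and lifts selectivity”.

The flask gave 47.0%, and 47.7% after theta, with delta best at 17 points against 0.72 points for theta. Left until 100 d, this flask read 49.5% of target, beside the branch share of 50.9%. Carried to the delta flask, the ratio of 67.5% to 50.9% scales the standing 47.0% up by 15 points, and that flask's simulated gain was 17 points.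

All constants were set for the occasion; the run is a simulation.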